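**Plan**

1. Retrosynthesis: remove the phenol benzyl group; take the C3 carbinol back to the C3 ketone (hydroxyl-directed syn reduction); cut the benzylic CH2–aryl bond; cut the two bonds from C3 to C1 and C2 back to a β-silyloxy ester and EtMgBr.
2. Enabling feature: the benzylic carbon C1 lies β to the oxygen-bearing C3 (aryl–C1–C2–C3–O), so C1, C2 and C3 can be held as a strained cyclopropanol ring. Opening that ring on palladium makes the normally electrophilic β-carbon of the C3 ketone a nucleophile (homoenolate, polarity reversal), which then joins the electrophilic carbon of an aryl bromide.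
3. Forward: C3–C14 come from methyl 3-oxododecanoate; C1–C2 come from EtMgBr as the temporary three-membered ring (Kulinkovich); ring opening and arylation give the protected ketol chain in one operation; desilylation, syn reduction and debenzylation finish the route.
4. Stereochemistry: C5 (R) from Noyori hydrogenation with the (R)-BINAP ruthenium catalyst; C3 (S) by 1,3-syn induction from C5 in the Narasaka–Prasad reduction.

Key step: step 5

Remark: chain carbons are numbered as in the target (C1 benzylic CH2, C3 and C5 carbinol carbons, C6–C14 the nonyl group); the target is the syn-(3S,5R) diol, and both starting materials are taken as catalogue chemicals.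

**Route**

Step 1
Reactants: 1 methyl 3-oxododecanoate
Product: 2 methyl (3R)-3-hydroxydodecanoate
Conditions: RuCl2[(R)-BINAP] (0.5 mol %), H2 (50 atm), MeOH, 50 °C
Reagents that add atoms: none
Why: Noyori asymmetric hydrogenation of a β-keto ester, in which the keto ester chelates ruthenium and the (R)-BINAP ligand directs hydride to one face of the ketone, which should give the (R)-carbinol that becomes C5 of the target.

Step 2
Reactants: 2 methyl (3R)-3-hydroxydodecanoate
Product: 3 methyl (3R)-3-[(tert-butyldimethylsilyl)oxy]dodecanoate
Conditions: TBSCl, imidazole, DMF, 0 °C to rt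
Reagents that add atoms: tert-butyldimethylsilyl chloride, CC(C)(C)[Si](C)(C)Cl
Why: Standard silylation of a secondary alcohol, which masks the hydroxyl against the Grignard/titanium chemistry of step 3 and the base of step 5 and does not touch the stereocentre.

Step 3
Reactants: 3 methyl (3R)-3-[(tert-butyldimethylsilyl)oxy]dodecanoate
Product: 4 1-[(2R)-2-[(tert-butyldimethylsilyl)oxy]undecyl]cyclopropan-1-ol
Conditions: EtMgBr (3 equiv, slow addition), Ti(OiPr)4 (0.2 equiv), THF, 0 °C to rt; aq. NH4Cl
Reagents that add atoms: ethylmagnesium bromide, CC[Mg]Br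
Why: Kulinkovich cyclopropanation, in which the titanacyclopropane formed from EtMgBr and Ti(OiPr)4 acts as a 1,2-dicarbanion and adds twice to the ester carbonyl, which should give the 1-substituted cyclopropanol with the silyl ether and the remote stereocentre unchanged.

Step 4
Reactants: 5 4-bromo-2-methoxyphenol
Product: 6 1-(benzyloxy)-4-bromo-2-methoxybenzene
Conditions: BnBr, K2CO3, DMF, rt
Reagents that add atoms: benzyl bromide, BrCc1ccccc1
Why: Williamson ether synthesis on the phenoxide, which keeps the acidic phenol out of the palladium step and leaves a group removable at the end by hydrogenolysis.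

Step 5
Reactants: 4 1-[(2R)-2-[(tert-butyldimethylsilyl)oxy]undecyl]cyclopropan-1-ol; 6 1-(benzyloxy)-4-bromo-2-methoxybenzene
Product: 7 (5R)-1-[4-(benzyloxy)-3-methoxyphenyl]-5-[(tert-butyldimethylsilyl)oxy]tetradecan-3-one
Conditions: Pd(OAc)2 (5 mol %), XPhos (10 mol %), Cs2CO3 (2 equiv), toluene, 80 °C
Reagents that add atoms: none
Why: Oxidative addition of aryl bromide 6 to zerovalent palladium (formed from Pd(OAc)2 and XPhos) gives an arylpalladium bromide, the cesium alkoxide of cyclopropanol 4 displaces bromide, and strain-driven β-carbon elimination opens the three-membered ring to an aryl(alkyl)palladium homoenolate, Ar–Pd–CH2CH2C(=O)R, whose reductive elimination forms the aryl–CH2 bond and unveils the C3 ketone. The closest known reaction type is the palladium-catalysed ring-opening cross-coupling of 1-alkylcyclopropanols with aryl bromides to give β-aryl ketones (ketone homoenolate arylation). No ring is closed and no stereocentre is created, and the C5 centre is not affected because it is not α to the carbonyl. Regiochemistry of ring opening is not an issue, since cleavage of either C(OH)–CH2 bond of the 1-monosubstituted cyclopropanol leads to the same homoenolate. The selectivity needed is reductive elimination over β-hydride elimination of the homoenolate (which would give the vinyl ketone and the reduced arene), and the bulky, electron-rich biarylphosphine should secure it, while the non-polar medium with an insoluble carbonate base should keep the β-silyloxy ketone from losing silanol.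

Step 6
Reactants: 7 (5R)-1-[4-(benzyloxy)-3-methoxyphenyl]-5-[(tert-butyldimethylsilyl)oxy]tetradecan-3-one
Product: 8 (5R)-1-[4-(benzyloxy)-3-methoxyphenyl]-5-hydroxytetradecan-3-one
Conditions: 48% aq. HF, MeCN, 0 °C to rt
Reagents that add atoms: none
Why: Acidic fluoride desilylation of a secondary silyl ether, conditions under which a β-hydroxy ketone should neither dehydrate nor undergo retro-aldol cleavage and the aryl benzyl ether should stay intact.

Step 7
Reactants: 8 (5R)-1-[4-(benzyloxy)-3-methoxyphenyl]-5-hydroxytetradecan-3-one
Product: 10 (3S,5R)-1-[4-(benzyloxy)-3-methoxyphenyl]tetradecane-3,5-diol, via diethylboron chelate 9 (not isolated)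
Conditions: Et2BOMe (1.1 equiv), THF/MeOH (4:1), −78 °C; then NaBH4, −78 °C; MeOH co-evaporation
Reagents that add atoms: none
Why: Narasaka–Prasad reduction, in which boron ties the C5 oxygen and the C3 carbonyl into a six-membered half-chair chelate with the nonyl group equatorial and external axial hydride delivery should give the 1,3-syn diol, that is (3S) from the (5R) centre.

Step 8
Reactants: 10 (3S,5R)-1-[4-(benzyloxy)-3-methoxyphenyl]tetradecane-3,5-diol
Product: 11 (3S,5R)-1-(4-hydroxy-3-methoxyphenyl)tetradecane-3,5-diol
Conditions: H2 (1 atm), 10% Pd/C, EtOAc, rt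
Reagents that add atoms: none
Why: Catalytic hydrogenolysis of an aryl benzyl ether, which should free the phenol without affecting the secondary alcohols, the arene or either stereocentre.

**Compound list**

1 | methyl 3-oxododecanoate | CCCCCCCCCC(=O)CC(=O)OC | starting material
2 | methyl (3R)-3-hydroxydodecanoate | CCCCCCCCC[C@@H](O)CC(=O)OC | intermediate
3 | methyl (3R)-3-[(tert-butyldimethylsilyl)oxy]dodecanoate | CCCCCCCCC[C@@H](O[Si](C)(C)C(C)(C)C)CC(=O)OC | intermediate
4 | 1-[(2R)-2-[(tert-butyldimethylsilyl)oxy]undecyl]cyclopropan-1-ol | CCCCCCCCC[C@@H](O[Si](C)(C)C(C)(C)C)CC1(O)CC1 | intermediate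
5 | 4-bromo-2-methoxyphenol | COc1cc(Br)ccc1O | starting material
6 | 1-(benzyloxy)-4-bromo-2-methoxybenzene | COc1cc(Br)ccc1OCc1ccccc1 | intermediate
7 | (5R)-1-[4-(benzyloxy)-3-methoxyphenyl]-5-[(tert-butyldimethylsilyl)oxy]tetradecan-3-one | CCCCCCCCC[C@@H](O[Si](C)(C)C(C)(C)C)CC(=O)CCc1ccc(OCc2ccccc2)c(OC)c1 | intermediate
8 | (5R)-1-[4-(benzyloxy)-3-methoxyphenyl]-5-hydroxytetradecan-3-one | CCCCCCCCC[C@@H](O)CC(=O)CCc1ccc(OCc2ccccc2)c(OC)c1 | intermediate
9 | diethylboron chelate of 8, not isolated (C5–O–BEt2 with the C3 carbonyl oxygen bound to boron in a six-membered ring) | CCCCCCCCC[C@@H]1CC(CCc2ccc(OCc3ccccc3)c(OC)c2)=[O+][B-](CC)(CC)O1 | intermediate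
10 | (3S,5R)-1-[4-(benzyloxy)-3-methoxyphenyl]tetradecane-3,5-diol | CCCCCCCCC[C@@H](O)C[C@@H](O)CCc1ccc(OCc2ccccc2)c(OC)c1 | intermediate
11 | (3S,5R)-1-(4-hydroxy-3-methoxyphenyl)tetradecane-3,5-diol | CCCCCCCCC[C@@H](O)C[C@@H](O)CCc1ccc(O)c(OC)c1 | target

**Step count and risks**

Total steps: 8. Longest linear sequence: 7 (steps 1, 2, 3, 5, 6, 7, 8); step 4 is a one-step side branch.

Steps most likely to fail:

1. Step 5. β-Hydride elimination of the palladium homoenolate may outpace reductive elimination, the cyclopropanol may open by base-induced protonation to the ethyl ketone, or the β-silyloxy ketone may lose silanol under the basic conditions. The fallback forms the same bond in the Heck manifold, where β-hydride elimination is the productive path. It sets out from 3 and comes back at 7. Ester 3 would be half-reduced with i-Bu2AlH (CH2Cl2, −78 °C) to (3R)-3-[(tert-butyldimethylsilyl)oxy]dodecanal F1. Addition of vinylmagnesium bromide (THF, −78 °C) should give (5R)-5-[(tert-butyldimethylsilyl)oxy]tetradec-1-en-3-ol F2 as a mixture of C3 epimers. Heck arylation of this secondary allylic alcohol with 6 (Pd(OAc)2, P(o-tol)3, NaHCO3, DMF, 90 °C) should place the aryl group on the terminal carbon; β-hydride elimination toward the carbinol and enol-to-ketone tautomerism should then deliver 7. Both epimers converge because the carbinol centre is erased.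

2. Step 3. Direct addition of EtMgBr to the ester may compete with transfer from the titanacyclopropane, or titanium turnover may stall next to the bulky silyloxy group, leaving unreacted ester. The fallback builds the ring by carbenoid addition to an enol ether instead. It sets out from 3 and comes back at 4. Ester 3 would be converted with MeNHOMe·HCl and i-PrMgCl (THF, −20 °C) into (3R)-3-[(tert-butyldimethylsilyl)oxy]-N-methoxy-N-methyldodecanamide F3. MeMgBr (THF, 0 °C) should give (4R)-4-[(tert-butyldimethylsilyl)oxy]tridecan-2-one F4. Kinetic enolisation on the methyl side (LiN(i-Pr)2, Me3SiCl, THF, −78 °C) should give (4R)-4-[(tert-butyldimethylsilyl)oxy]-2-[(trimethylsilyl)oxy]tridec-1-ene F5. Simmons–Smith cyclopropanation (Et2Zn, CH2I2, CH2Cl2, 0 °C) should give tert-butyldimethyl({(2R)-1-[1-(trimethylsilyloxy)cyclopropyl]undecan-2-yl}oxy)silane F6. K2CO3 in MeOH at 0 °C should then remove only the trimethylsilyl group and give 4.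

3. Step 7. Facial selectivity may be poor if boron chelation is incomplete and the unchelated ketone is reduced in the background, which would give the anti diol. The fallback replaces substrate control by catalyst control. It sets out from 8 and comes back at 10. Hydroxyl-directed asymmetric hydrogenation of the β-hydroxy ketone with RuCl2[(S)-BINAP], H2 (50 atm) in MeOH should set the (3S) centre through the ligand, by analogy with the sense seen for β-keto esters, and the ruthenium catalyst should not cleave the benzyl ether. This fallback makes no new compound (F0).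

**Further compounds**

F1 | step 5 | (3R)-3-[(tert-butyldimethylsilyl)oxy]dodecanal | CCCCCCCCC[C@@H](O[Si](C)(C)C(C)(C)C)CC=O
F2 | step 5 | (5R)-5-[(tert-butyldimethylsilyl)oxy]tetradec-1-en-3-ol (both C3 epimers) | CCCCCCCCC[C@@H](O[Si](C)(C)C(C)(C)C)CC(O)C=C
F3 | step 3 | (3R)-3-[(tert-butyldimethylsilyl)oxy]-N-methoxy-N-methyldodecanamide | CCCCCCCCC[C@@H](O[Si](C)(C)C(C)(C)C)CC(=O)N(C)OC
F4 | step 3 | (4R)-4-[(tert-butyldimethylsilyl)oxy]tridecan-2-one | CCCCCCCCC[C@@H](O[Si](C)(C)C(C)(C)C)CC(C)=O
F5 | step 3 | (4R)-4-[(tert-butyldimethylsilyl)oxy]-2-[(trimethylsilyl)oxy]tridec-1-ene | CCCCCCCCC[C@@H](O[Si](C)(C)C(C)(C)C)CC(=C)O[Si](C)(C)C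
F6 | step 3 | tert-butyldimethyl({(2R)-1-[1-(trimethylsilyloxy)cyclopropyl]undecan-2-yl}oxy)silane | CCCCCCCCC[C@@H](O[Si](C)(C)C(C)(C)C)CC1(O[Si](C)(C)C)CC1
F0 | step 7 | none | none
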